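The five-membered end ring C2–C3–C4–C5–C6 (carotenoid numbering), carrying isopropenyl on C2, methyl and hydroxyl on C5 and the polyene carbon C7 on C6, is a limonene skeleton whose ring alkene has been cut and re-closed between C5 and C6. Everything rests on that C5–C6 disconnection: one amine-catalysed aldol condensation closes the ring and delivers the C5=C6 enal with all ten end-group carbons and the C2 stereocentre in place. Its precursor is the open-chain 1,6-keto aldehyde (S)-3-isopropenyl-6-oxoheptanal from (S)-limonene. Anti epoxidation, inverting hydrogenolysis at C6 and a C15 + C10 + C15 Wittig assembly finish the carotenoid.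

Key step: step 3

Assumption: pseudoionone is used as its (3E,5E) isomer (commercial material enriched by fractional distillation if needed); locants with and without primes follow the carotenoid numbering of the target.

Step 1
Reactants: 1 (S)-(−)-limonene
Product: 2 (4S)-limonene 1,2-oxide (cis/trans mixture at the epoxide carbons)
Conditions: mCPBA (1.0 equiv), CH2Cl2, 0 °C
Reagents that add atoms: mCPBA (3-chloroperoxybenzoic acid), O=C(OO)c1cccc(Cl)c1
Why: Prilezhaev epoxidation should be faster at the electron-richer trisubstituted ring alkene than at the 1,1-disubstituted isopropenyl group, and the diastereomer mixture at the epoxide is of no consequence because both of its carbons become carbonyl carbons in step 2.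

Step 2
Reactants: 2 (4S)-limonene 1,2-oxide
Product: 4 (S)-3-isopropenyl-6-oxoheptanal, via limonene-1,2-diol 3 (not isolated)
Conditions: H5IO6 (1.1 equiv), THF/H2O, 0 °C → rt
Reagents that add atoms: water, O
Why: Aqueous periodic acid should first open the epoxide to the trans-diol and then cleave it (Malaprade glycol cleavage), so both epoxide diastereomers converge on one keto aldehyde; the stereocentre is α to neither carbonyl and the isopropenyl group is inert to the reagent.

Step 3
Reactants: 4 (S)-3-isopropenyl-6-oxoheptanal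
Product: 7 (R)-2-methyl-5-(prop-1-en-2-yl)cyclopent-1-ene-1-carbaldehyde, via enamine 5 (not isolated), via aldol adduct 6 (not isolated)
Conditions: piperidine (0.2 equiv), AcOH (0.2 equiv), toluene, 80 °C
Reagents that add atoms: none
Why: Piperidinium acetate condenses reversibly with the aldehyde, not with the slower methyl ketone, to give enamine 5, whose nucleophilic carbon (future C6) attacks the ketone carbon (future C5); the hydroxy iminium so formed (aldol 6 after hydrolysis) loses water through its enamine, and hydrolysis releases the tetrasubstituted enal 7 and the amine. The closest known reaction type is the amine-salt-catalysed intramolecular aldol condensation of a 1,6-keto aldehyde obtained by oxidative cleavage of a 1-methylcyclohexene. The ring C2–C3–C4–C5–C6 closes in the 5-(enolexo)-exo-trig mode. No stereocentre is created, since C5 and C6 end as alkene carbons, and C2 is kept because it is β to the aldehyde and carries no acidified hydrogen. The selectivity needed is regiochemical and is not guaranteed by ring size: enolisation of the ketone CH2 (C4) and attack on the aldehyde carbon would also close a five-membered ring and give 1-acetyl-4-isopropenylcyclopentene, the product expected from hydroxide-mediated cyclisation. It is secured by running the closure through the aldehyde-derived enamine in a weakly acidic, non-enolising medium, in which the unhindered aldehyde is the only carbonyl that forms an enamine at a useful rate.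

Step 4
Reactants: 7 (R)-2-methyl-5-(prop-1-en-2-yl)cyclopent-1-ene-1-carbaldehyde
Product: 8 (1R,2R,5S)-5-methyl-2-(prop-1-en-2-yl)-6-oxabicyclo[3.1.0]hexane-1-carbaldehyde
Conditions: 30% H2O2 (3 equiv), aq NaOH (cat., pH 8–9), MeOH, 0 °C
Reagents that add atoms: hydrogen peroxide, OO
Why: In this Weitz–Scheffer nucleophilic epoxidation hydroperoxide adds to the β-carbon C5 and the enolate closes onto oxygen at C6, so only the electron-poor C5=C6 bond reacts and the isopropenyl alkene is left alone; oxygen should enter on the ring face opposite the C2 isopropenyl group, because the C6–O bond forms next to C2, which sets C5 and C6 together.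

Step 5
Reactants: 8 (1R,2R,5S)-5-methyl-2-(prop-1-en-2-yl)-6-oxabicyclo[3.1.0]hexane-1-carbaldehyde
Product: 9 (3E)-4-[(1R,2R,5S)-5-methyl-2-(prop-1-en-2-yl)-6-oxabicyclo[3.1.0]hexan-1-yl]but-3-en-2-one
Conditions: Ph3P=CHC(O)CH3 (1.5 equiv), toluene, 80 °C
Reagents that add atoms: 1-(triphenylphosphoranylidene)propan-2-one, CC(=O)C=P(c1ccccc1)(c1ccccc1)c1ccccc1
Why: Wittig olefination with a keto-stabilised ylide should give the (E)-enone under neutral conditions that leave the epoxide untouched, and the aldehyde has no α-hydrogen to epimerise.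

Step 6
Reactants: 9 (3E)-4-[(1R,2R,5S)-5-methyl-2-(prop-1-en-2-yl)-6-oxabicyclo[3.1.0]hexan-1-yl]but-3-en-2-one
Product: 10 (3E)-4-[(1R,2S,5S)-2-hydroxy-2-methyl-5-(prop-1-en-2-yl)cyclopentyl]but-3-en-2-one
Conditions: Pd2(dba)3·CHCl3 (2.5 mol %), n-Bu3P (5 mol %), HCO2H (5 equiv), Et3N (2 equiv), 1,4-dioxane, rt
Reagents that add atoms: none
Why: In this palladium-catalysed formate hydrogenolysis of an alkenyl oxirane (a Tsuji–Trost-type allylic reduction) zerovalent palladium ionises the allylic C6–O bond from the face opposite to oxygen, the palladium-bound formate loses CO2, and hydride passes from the metal to C6, the allyl terminus remote from the acyl group, so C6–O is replaced by C6–H with inversion while the (E)-enone stays conjugated; the side chain thereby ends cis to the C5 hydroxyl and trans to isopropenyl, and the (E)-geometry at C7=C8 should prevent face exchange of the allyl unit.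

Step 7
Reactants: 10 (3E)-4-[(1R,2S,5S)-2-hydroxy-2-methyl-5-(prop-1-en-2-yl)cyclopentyl]but-3-en-2-one
Product: 11 (1S,2R,3S)-2-[(1E)-3-hydroxy-3-methylpenta-1,4-dien-1-yl]-1-methyl-3-(prop-1-en-2-yl)cyclopentan-1-ol (both epimers at the side-chain carbinol)
Conditions: CH2=CHMgBr (3 equiv), THF, −40 → 0 °C; aqueous work-up
Reagents that add atoms: vinylmagnesium bromide, C=C[Mg]Br
Why: Grignard 1,2-addition to the methyl ketone, the way vinyl ionols are made, should follow deprotonation of the C5 hydroxyl by the first equivalent; the new carbinol centre at C9 forms as an epimer mixture that does not matter because C9 becomes an alkene carbon in step 8.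

Step 8
Reactants: 11 (1S,2R,3S)-2-[(1E)-3-hydroxy-3-methylpenta-1,4-dien-1-yl]-1-methyl-3-(prop-1-en-2-yl)cyclopentan-1-ol
Product: 12 [(2E,4E)-5-[(1R,2S,5S)-2-hydroxy-2-methyl-5-(prop-1-en-2-yl)cyclopentyl]-3-methylpenta-2,4-dien-1-yl]triphenylphosphonium bromide
Conditions: PPh3·HBr (1.05 equiv), MeOH, 0 °C → rt; crystallisation
Reagents that add atoms: triphenylphosphine hydrobromide, [Br-].[PH+](c1ccccc1)(c1ccccc1)c1ccccc1
Why: In this acid-mediated allylic transposition (SN1′) the tertiary bis-allylic alcohol ionises to a pentadienyl cation that PPh3 captures at the unhindered terminus C11, the standard entry to C15 Wittig salts; the non-allylic C5 alcohol and the isopropenyl group should withstand the weakly acidic phosphonium bromide, and crystallisation should enrich the (9E) salt.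

Step 9
Reactants: 13 pseudoionone [(3E,5E)-6,10-dimethylundeca-3,5,9-trien-2-one]
Product: 14 (4E,6E)-3,7,11-trimethyldodeca-1,4,6,10-tetraen-3-ol (racemic)
Conditions: CH2=CHMgBr (1.3 equiv), THF, −20 → 0 °C; aqueous work-up
Reagents that add atoms: vinylmagnesium bromide, C=C[Mg]Br
Why: Grignard 1,2-addition to the dienone carbonyl should give the tertiary vinyl carbinol, whose stereocentre is lost in step 10.

Step 10
Reactants: 14 (4E,6E)-3,7,11-trimethyldodeca-1,4,6,10-tetraen-3-ol
Product: 15 [(2E,4E,6E)-3,7,11-trimethyldodeca-2,4,6,10-tetraen-1-yl]triphenylphosphonium bromide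
Conditions: PPh3·HBr (1.05 equiv), MeOH, 0 °C → rt; crystallisation
Reagents that add atoms: triphenylphosphine hydrobromide, [Br-].[PH+](c1ccccc1)(c1ccccc1)c1ccccc1
Why: The same acid-mediated allylic transposition (SN1′) as in step 8 should place phosphorus on the terminal carbon C11′ and give the acyclic C15 Wittig salt; the isolated trisubstituted alkene tolerates the reagent.

Step 11
Reactants: 15 [(2E,4E,6E)-3,7,11-trimethyldodeca-2,4,6,10-tetraen-1-yl]triphenylphosphonium bromide; 16 (2E,4E,6E)-2,7-dimethylocta-2,4,6-trienedial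
Product: 18 (2E,4E,6E,8E,10E,12E,14E)-2,7,11,15,19-pentamethylicosa-2,4,6,8,10,12,14,18-octaenal (apo-12′-lycopenal), via ylide 17 (not isolated)
Conditions: NaOMe (1.05 equiv), 15 added slowly to 16 (2 equiv), CH2Cl2/MeOH, 0 °C → rt; crystallisation
Reagents that add atoms: none
Why: Wittig olefination of one aldehyde group of the symmetrical dial, in which slow addition of the ylide to excess dial should limit double condensation and the semi-stabilised allylic ylide should give mainly the (E)-alkene at C11′=C12′.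

Step 12
Reactants: 12 [(2E,4E)-5-[(1R,2S,5S)-2-hydroxy-2-methyl-5-(prop-1-en-2-yl)cyclopentyl]-3-methylpenta-2,4-dien-1-yl]triphenylphosphonium bromide; 18 apo-12′-lycopenal
Product: 21 (all-E,2S,5S,6R)-1,16-didehydro-2,6-cyclolycopen-5-ol (target CNP0222499.1), via ylide 19 (not isolated), via crude Z/E mixture 20 (not isolated)
Conditions: NaOMe (1.1 equiv), CH2Cl2/MeOH, rt, dark, argon; then heptane, 80 °C; crystallisation
Reagents that add atoms: none
Why: Wittig olefination forms C11=C12 without touching the tertiary alcohol or any stereocentre (none is α to an acidifying group), and the sterically hindered 11Z isomer formed alongside should equilibrate on heating to the all-E polyene, which crystallises.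

Compound list
1 | (S)-(−)-limonene | C=C(C)[C@@H]1CC=C(C)CC1 | starting material
2 | (4S)-limonene 1,2-oxide, (4S)-1-methyl-4-(prop-1-en-2-yl)-7-oxabicyclo[4.1.0]heptane, cis/trans mixture at the epoxide carbons | C=C(C)[C@@H]1CC2OC2(C)CC1 | intermediate
3 | limonene-1,2-diol, expected mainly as (1R,2R,4S)-p-menth-8-ene-1,2-diol | C=C(C)[C@H]1CC[C@@](C)(O)[C@H](O)C1 | intermediate
4 | (S)-3-isopropenyl-6-oxoheptanal | C=C(C)[C@H](CC=O)CCC(C)=O | intermediate
5 | (5S,6E)-7-(piperidin-1-yl)-5-(prop-1-en-2-yl)hept-6-en-2-one (aldehyde enamine) | C=C(C)[C@H](/C=C/N1CCCCC1)CCC(C)=O | intermediate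
6 | (5S)-2-hydroxy-2-methyl-5-(prop-1-en-2-yl)cyclopentane-1-carbaldehyde (aldol adduct, drawn as the free aldehyde; in the flask in equilibrium with its piperidine iminium; diastereomer mixture at the two new centres, both lost on dehydration) | C=C(C)[C@H]1CCC(C)(O)C1C=O | intermediate
7 | (R)-2-methyl-5-(prop-1-en-2-yl)cyclopent-1-ene-1-carbaldehyde | C=C(C)[C@H]1CCC(C)=C1C=O | intermediate
8 | (1R,2R,5S)-5-methyl-2-(prop-1-en-2-yl)-6-oxabicyclo[3.1.0]hexane-1-carbaldehyde (epoxide oxygen anti to isopropenyl) | C=C(C)[C@H]1CC[C@]2(C)O[C@]12C=O | intermediate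
9 | (3E)-4-[(1R,2R,5S)-5-methyl-2-(prop-1-en-2-yl)-6-oxabicyclo[3.1.0]hexan-1-yl]but-3-en-2-one | C=C(C)[C@H]1CC[C@]2(C)O[C@]12/C=C/C(C)=O | intermediate
10 | (3E)-4-[(1R,2S,5S)-2-hydroxy-2-methyl-5-(prop-1-en-2-yl)cyclopentyl]but-3-en-2-one | C=C(C)[C@H]1CC[C@](C)(O)[C@@H]1/C=C/C(C)=O | intermediate
11 | (1S,2R,3S)-2-[(1E)-3-hydroxy-3-methylpenta-1,4-dien-1-yl]-1-methyl-3-(prop-1-en-2-yl)cyclopentan-1-ol, both epimers at the side-chain carbinol | C=C(C)[C@H]1CC[C@](C)(O)[C@@H]1/C=C/C(C)(O)C=C | intermediate
12 | [(2E,4E)-5-[(1R,2S,5S)-2-hydroxy-2-methyl-5-(prop-1-en-2-yl)cyclopentyl]-3-methylpenta-2,4-dien-1-yl]triphenylphosphonium bromide | C=C(C)[C@H]1CC[C@](C)(O)[C@@H]1/C=C/C(C)=C/C[P+](c1ccccc1)(c1ccccc1)c1ccccc1.[Br-] | intermediate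
13 | pseudoionone, (3E,5E)-6,10-dimethylundeca-3,5,9-trien-2-one | CC(C)=CCC/C(C)=C/C=C/C(C)=O | starting material
14 | (4E,6E)-3,7,11-trimethyldodeca-1,4,6,10-tetraen-3-ol, racemic | CC(C)=CCC/C(C)=C/C=C/C(C)(O)C=C | intermediate
15 | [(2E,4E,6E)-3,7,11-trimethyldodeca-2,4,6,10-tetraen-1-yl]triphenylphosphonium bromide | CC(C)=CCC/C(C)=C/C=C/C(C)=C/C[P+](c1ccccc1)(c1ccccc1)c1ccccc1.[Br-] | intermediate
16 | (2E,4E,6E)-2,7-dimethylocta-2,4,6-trienedial | O=C/C(C)=C/C=C/C=C(\C)C=O | starting material
17 | [(2E,4E,6E)-3,7,11-trimethyldodeca-2,4,6,10-tetraen-1-ylidene]triphenylphosphorane (ylide of 15) | CC(C)=CCC/C(C)=C/C=C/C(C)=C/C=P(c1ccccc1)(c1ccccc1)c1ccccc1 | intermediate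
18 | (2E,4E,6E,8E,10E,12E,14E)-2,7,11,15,19-pentamethylicosa-2,4,6,8,10,12,14,18-octaenal (apo-12′-lycopenal) | O=C/C(C)=C/C=C/C=C(C)/C=C/C=C(C)/C=C/C=C(\C)CCC=C(C)C | intermediate
19 | [(2E,4E)-5-[(1R,2S,5S)-2-hydroxy-2-methyl-5-(prop-1-en-2-yl)cyclopentyl]-3-methylpenta-2,4-dien-1-ylidene]triphenylphosphorane (ylide of 12) | C=C(C)[C@H]1CC[C@](C)(O)[C@@H]1/C=C/C(C)=C/C=P(c1ccccc1)(c1ccccc1)c1ccccc1 | intermediate
20 | crude Wittig product, the target constitution as a mixture of 11E and 11Z isomers | C=C(C)[C@H]1CC[C@](C)(O)[C@@H]1/C=C/C(C)=C/C=CC(/C)=C/C=C/C=C(C)/C=C/C=C(C)/C=C/C=C(\C)CCC=C(C)C | intermediate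
21 | (all-E,2S,5S,6R)-1,16-didehydro-2,6-cyclolycopen-5-ol, CNP0222499.1 | C=C(C)[C@H]1CC[C@](C)(O)[C@@H]1/C=C/C(C)=C/C=C/C(C)=C/C=C/C=C(C)/C=C/C=C(C)/C=C/C=C(\C)CCC=C(C)C | target

Total step count: 12 (steps 1–8 and 12 on the ring side, steps 9–11 for the C25 aldehyde).
Longest linear sequence: 9 steps (steps 1–8, then step 12).

Steps most likely to fail

Step 6. Hydride transfer in the allyl-palladium stage may lose regio- or stereocontrol: delivery to C8 would give the deconjugated C6=C7 alkene, face exchange would erode the C6 configuration, and the enone may suffer competing 1,4-reduction. The fallback changes the acyl group that steers the hydride to an ester, the substrate class on which this hydrogenolysis is best established, and installs the methyl ketone only after C6 is set. It sets out from 8. Horner–Wadsworth–Emmons olefination with triethyl phosphonoacetate (NaH, THF, 0 °C) should give ethyl (2E)-3-[(1R,2R,5S)-5-methyl-2-(prop-1-en-2-yl)-6-oxabicyclo[3.1.0]hexan-1-yl]prop-2-enoate F1. The same Pd2(dba)3·CHCl3/n-Bu3P/HCO2H/Et3N hydrogenolysis should give ethyl (2E)-3-[(1R,2S,5S)-2-hydroxy-2-methyl-5-(prop-1-en-2-yl)cyclopentyl]prop-2-enoate F2. MeNH(OMe)·HCl with i-PrMgCl (THF, −20 °C) should convert it into (2E)-3-[(1R,2S,5S)-2-hydroxy-2-methyl-5-(prop-1-en-2-yl)cyclopentyl]-N-methoxy-N-methylprop-2-enamide F3. Weinreb ketone synthesis with MeMgBr (THF, 0 °C) brings the route back at 10.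

Step 4. Conjugate addition of hydroperoxide to the tetrasubstituted enal may be sluggish, alkaline peroxide may degrade the aldehyde oxidatively, and facial selectivity may be poor. The fallback moves the epoxidation to the alcohol oxidation level, where a hydroxyl-directed electrophilic oxidant can be used. It sets out from 7. Luche reduction (NaBH4, CeCl3·7H2O, MeOH, 0 °C) should give [(5R)-2-methyl-5-(prop-1-en-2-yl)cyclopent-1-en-1-yl]methanol F4. VO(acac)2 (cat.) with t-BuOOH in CH2Cl2 at 0 °C should epoxidise only the allylic-alcohol alkene, on the face away from isopropenyl, to give [(1S,2R,5S)-5-methyl-2-(prop-1-en-2-yl)-6-oxabicyclo[3.1.0]hexan-1-yl]methanol F5. Dess–Martin oxidation (CH2Cl2, NaHCO3) returns to the route at 8.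

Step 8. The acid-mediated ionisation may be accompanied by elimination from the pentadienyl cation, by participation or loss of the C5 hydroxyl, and by scrambling of the C9=C10 geometry. The fallback introduces phosphorus by SN2 displacement on a primary allylic bromide instead of through a carbocation. It sets out from 10. Horner–Wadsworth–Emmons olefination with the preformed sodium salt of triethyl phosphonoacetate (THF, rt) and separation of the minor 9Z isomer should give ethyl (2E,4E)-5-[(1R,2S,5S)-2-hydroxy-2-methyl-5-(prop-1-en-2-yl)cyclopentyl]-3-methylpenta-2,4-dienoate F6. Reduction with i-Bu2AlH (CH2Cl2, −78 °C) should give (1S,2R,3S)-2-[(1E,3E)-5-hydroxy-3-methylpenta-1,3-dien-1-yl]-1-methyl-3-(prop-1-en-2-yl)cyclopentan-1-ol F7. Appel bromination of the primary allylic hydroxyl only (CBr4, PPh3, CH2Cl2, 0 °C) should give (1S,2R,3S)-2-[(1E,3E)-5-bromo-3-methylpenta-1,3-dien-1-yl]-1-methyl-3-(prop-1-en-2-yl)cyclopentan-1-ol F8. PPh3 in EtOAc at rt then gives the salt, and the route is rejoined at 12.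

Further compounds
F1 | step 6 | ethyl (2E)-3-[(1R,2R,5S)-5-methyl-2-(prop-1-en-2-yl)-6-oxabicyclo[3.1.0]hexan-1-yl]prop-2-enoate | C=C(C)[C@H]1CC[C@]2(C)O[C@]12/C=C/C(=O)OCC
F2 | step 6 | ethyl (2E)-3-[(1R,2S,5S)-2-hydroxy-2-methyl-5-(prop-1-en-2-yl)cyclopentyl]prop-2-enoate | C=C(C)[C@H]1CC[C@](C)(O)[C@@H]1/C=C/C(=O)OCC
F3 | step 6 | (2E)-3-[(1R,2S,5S)-2-hydroxy-2-methyl-5-(prop-1-en-2-yl)cyclopentyl]-N-methoxy-N-methylprop-2-enamide | C=C(C)[C@H]1CC[C@](C)(O)[C@@H]1/C=C/C(=O)N(C)OC
F4 | step 4 | [(5R)-2-methyl-5-(prop-1-en-2-yl)cyclopent-1-en-1-yl]methanol | C=C(C)[C@H]1CCC(C)=C1CO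
F5 | step 4 | [(1S,2R,5S)-5-methyl-2-(prop-1-en-2-yl)-6-oxabicyclo[3.1.0]hexan-1-yl]methanol | C=C(C)[C@H]1CC[C@]2(C)O[C@]12CO
F6 | step 8 | ethyl (2E,4E)-5-[(1R,2S,5S)-2-hydroxy-2-methyl-5-(prop-1-en-2-yl)cyclopentyl]-3-methylpenta-2,4-dienoate | C=C(C)[C@H]1CC[C@](C)(O)[C@@H]1/C=C/C(C)=C/C(=O)OCC
F7 | step 8 | (1S,2R,3S)-2-[(1E,3E)-5-hydroxy-3-methylpenta-1,3-dien-1-yl]-1-methyl-3-(prop-1-en-2-yl)cyclopentan-1-ol | C=C(C)[C@H]1CC[C@](C)(O)[C@@H]1/C=C/C(C)=C/CO
F8 | step 8 | (1S,2R,3S)-2-[(1E,3E)-5-bromo-3-methylpenta-1,3-dien-1-yl]-1-methyl-3-(prop-1-en-2-yl)cyclopentan-1-ol | C=C(C)[C@H]1CC[C@](C)(O)[C@@H]1/C=C/C(C)=C/CBr
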